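You charge substrate alone and at the end count how the charge is shared among target (dissolved plus crystals), isomer of the product B and isomer of the product A.

    crystals ⇌ target, rate k1*(cs1 - [target]) while solid is left; crystals form when [target] > cs1 (cs1 = 46 mM, k1 = 0.00502 min⁻¹)
    substrate → target (k2 = 0.00411 min⁻¹, Ea2 = 121 kJ mol⁻¹)
    substrate ⇌ other conformer (K3 = 0.060, k3 = 7.78 × 10⁻⁴ min⁻¹, Ea3 = 114 kJ mol⁻¹, ΔH3 = 27.0 kJ mol⁻¹)
    other conformer → isomer of the product A (k4 = 0.00116 min⁻¹, Ea4 = 127 kJ mol⁻¹)
    target ⇌ isomer of the product B (K5 = 8.65, k5 = 4.99 × 10⁻⁴ min⁻¹, Ea5 = 116 kJ mol⁻¹, ΔH5 = −28.0 kJ mol⁻¹)
    (constants at 110 °C)
the same everywhere: substrate 1.5 M; time 10 d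

| charge | temperature | remark |
|---|---|---|
| cedar | 110 °C |  |
| alder | 90 °C |  |
| elm |  | at 90 °C until 50 h, from then on at 110 °C |
- for target the crystals are counted in
- as a solid, counted per litre of solution: crystals
- the list of constants is for 110 °C, to be carried to other temperatures by the activation energies and enthalpies
- in a conversion other conformer counts as not yet reacted
* the best flask by amount of target, in percent of the substrate charged; "all alike" if 1.5 percentage points covers them all (cedar / alder / elm / all alike)
* amount of target at the end, in percent of the substrate charged, cedar
* amount of target at the end, in percent of the substrate charged, alder
* amount of target at the end, in percent of the substrate charged, elm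

My own reckoning goes down the ladder from the fastest rung, taking the solubility and the dissolution coefficient as equal at both temperatures, since no temperature data are given for them. Excess dissolved target passes into crystals with a halving time of 0.0959 d, while substrate halves in 0.117 d in cedar and 0.949 d in alder. In alder other conformer relaxes in 0.161 d, so it follows substrate as a pre-equilibrium, and it drains about 1.69% of the charge to isomer of the product A in cedar and 0.957% in alder.

While substrate pours in, dissolved target stands above solubility, and that excess feeds isomer of the product B with a burst of 9.94% of the charge in cedar. The forward step runs 7.43 times slower in alder, so there the burst is 1.34%.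

The slowest rung is what you should watch. With crystals present, dissolved target is held at solubility, so isomer of the product B climbs towards a ceiling, the equilibrium constant times the solubility over the charge: 26.5% of the charge at 110 °C. That leaves crystals of 68.7%, so solid remains. The approach then runs with a time constant of 12.0 d in cedar, the equilibrium constant over the forward rate constant. In alder the equilibrium constant is 1.62 times larger, so the ceiling is 43.0% and the time constant 145 d, which is longer than the 6.69 d of the solution by itself.

Joining both ends, the burst at the start and the ceiling at the end, gives 19.3% of isomer of the product B in cedar, hence 79.0% target. Alder gets 4.12%, hence 94.9% target. Elm keeps 21.8% substrate at the change, and for the hot stretch I use an effective start of 3.83% of isomer of the product B; this is not what elm holds on entering, because it adds to the part I reckon formed in the cold stretch the burst still to come from that remaining substrate after the change. From this effective start my reckoning grows to 14.8%, so elm ends near 84.1% target.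

The forecast names alder, with 80% for cedar, 95% for alder and 84% for elm, holding that “crystallisation limits that loss”. For cedar I stand lower, at 79.0%.

The simulation gives alder as best, with 80.3% in cedar, 95.0% in alder and 84.9% in elm. Set against the approach times, the run of 10 d compares with 12.0 d in cedar and 145 d in alder, and at 10.0 d isomer of the product B reads 18.2% in cedar and 4.02% in alder. After 100 d cedar reads 26.5% against its ceiling of 26.5%, while alder reads 21.9%, about half of its ceiling of 43.0%.

The constants used here are made up; the flask was simulated.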